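Assumption: the target has no stereocentre and no stereogenic double bond, so there is nothing to control stereochemically; methyl orsellinate and octanoyl chloride are taken as commercial starting materials.

**Retrosynthetic overview**
- Target ⇒ (benzyl hydrogenolysis, ketal hydrolysis) bis-benzyl, bis-dioxolane depside ⇒ cut the depside C(=O)–OAr bond (carbodiimide esterification) into a protected benzoic acid and a 2,4-dihydroxybenzoate.
- Both halves come from one intermediate, methyl 2,4-bis(benzyloxy)-6-[(2-heptyl-1,3-dioxolan-2-yl)methyl]benzoate (saponification gives the acid; hydrogenolysis gives the phenol).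
- Key C–C disconnection ArCH2–C(=O)C7H15: crossed Claisen-type condensation of the laterally lithiated toluate (vinylogous ester enolate of dibenzyl methyl orsellinate) with an octanoyl donor (Weinreb amide from octanoyl chloride).
- Rings: both benzene rings are bought preformed in methyl orsellinate and no carbocycle is built; only the two temporary dioxolane rings are formed (after the Claisen step) and opened again before the final hydrogenolysis.

**Route**

Step 1
Reactants: 1 octanoyl chloride
Product: 2 N-methoxy-N-methyloctanamide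
Conditions: MeNH(OMe)·HCl (1.1 equiv), Et3N (2.3 equiv), CH2Cl2, 0 °C → rt
Reagents that add atoms: N,O-dimethylhydroxylamine hydrochloride, CNOC.Cl
Why: Nucleophilic acyl substitution (Weinreb amide formation) of a reactive acid chloride by the free-based amine is fast and clean.

Step 2
Reactants: 3 methyl 2,4-dihydroxy-6-methylbenzoate (methyl orsellinate)
Product: 4 methyl 2,4-bis(benzyloxy)-6-methylbenzoate
Conditions: BnBr (2.4 equiv), K2CO3 (3 equiv), DMF, 60 °C
Reagents that add atoms: benzyl bromide, BrCc1ccccc1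
Why: Williamson ether synthesis; warming in DMF also alkylates the hydrogen-bonded 2-OH, removing both acidic protons before the strong-base step and installing groups that come off by neutral hydrogenolysis.

Step 3
Reactants: 4 methyl 2,4-bis(benzyloxy)-6-methylbenzoate; 2 N-methoxy-N-methyloctanamide
Product: 7 methyl 2,4-bis(benzyloxy)-6-(2-oxononyl)benzoate, via benzylic lithium dienolate 5 (not isolated), via lithium hemiaminal alkoxide 6 (not isolated)
Conditions: LDA (2.0 equiv), THF, −78 °C, 15 min; then 2 (1.3 equiv), −78 → −40 °C; AcOH/THF quench at −78 °C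
Reagents that add atoms: none
Why: Lateral lithiation of the o-toluate gives a vinylogous ester enolate whose C-acylation is a crossed Claisen-type condensation; the chelated tetrahedral adduct from the Weinreb donor stops over-addition and keeps the ketone masked from base until the cold quench (no stereocentre is formed).

Step 4
Reactants: 7 methyl 2,4-bis(benzyloxy)-6-(2-oxononyl)benzoate
Product: 8 methyl 2,4-bis(benzyloxy)-6-[(2-heptyl-1,3-dioxolan-2-yl)methyl]benzoate
Conditions: TMSOCH2CH2OTMS (3 equiv), TMSOTf (0.1 equiv), CH2Cl2, −78 → −20 °C; pyridine quench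
Reagents that add atoms: 1,2-bis(trimethylsilyloxy)ethane, C[Si](C)(C)OCCO[Si](C)(C)C
Why: Noyori ketalisation proceeds at low temperature under aprotic conditions, so the ketone is masked before enol-lactonisation onto the ortho ester (isocoumarin formation) can compete.

Step 5
Reactants: 8 methyl 2,4-bis(benzyloxy)-6-[(2-heptyl-1,3-dioxolan-2-yl)methyl]benzoate
Product: 10 2,4-bis(benzyloxy)-6-[(2-heptyl-1,3-dioxolan-2-yl)methyl]benzoic acid, via potassium carboxylate 9 (not isolated)
Conditions: KOH (10 equiv), DMSO/H2O 4:1, 90 °C; then cold 1 M HCl to pH 4–5 at 0 °C, immediate EtOAc extraction, used at once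
Reagents that add atoms: potassium hydroxide, [K+].[OH-]
Why: Saponification of the di-ortho-substituted ester needs poorly solvated hydroxide in hot aqueous DMSO; benzyl ethers and the ketal are inert to base, and the brief cold, weakly acidic work-up spares the ketal.

Step 6
Reactants: 8 methyl 2,4-bis(benzyloxy)-6-[(2-heptyl-1,3-dioxolan-2-yl)methyl]benzoate
Product: 11 methyl 6-[(2-heptyl-1,3-dioxolan-2-yl)methyl]-2,4-dihydroxybenzoate
Conditions: H2 (1 atm), 10% Pd/C, EtOAc, rt
Reagents that add atoms: none
Why: Catalytic hydrogenolysis removes both O-benzyl groups under neutral conditions that leave the ketal and methyl ester untouched.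

Step 7
Reactants: 10 2,4-bis(benzyloxy)-6-[(2-heptyl-1,3-dioxolan-2-yl)methyl]benzoic acid; 11 methyl 6-[(2-heptyl-1,3-dioxolan-2-yl)methyl]-2,4-dihydroxybenzoate
Product: 13 methyl 4-({2,4-bis(benzyloxy)-6-[(2-heptyl-1,3-dioxolan-2-yl)methyl]benzoyl}oxy)-6-[(2-heptyl-1,3-dioxolan-2-yl)methyl]-2-hydroxybenzoate, via O-acylisourea 12 (not isolated)
Conditions: DCC (1.2 equiv), DMAP (0.2 equiv), CH2Cl2, 0 °C → rt
Reagents that add atoms: none
Why: Steglich esterification under non-acidic conditions tolerates both ketals and acylates only the 4-OH, because the 2-OH is hydrogen-bonded to the ester carbonyl, more hindered and less nucleophilic.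

Step 8
Reactants: 13 bis-dioxolane dibenzyl depside
Product: 14 methyl 4-{[2,4-bis(benzyloxy)-6-(2-oxononyl)benzoyl]oxy}-2-hydroxy-6-(2-oxononyl)benzoate
Conditions: 1 M aq. HCl/THF 1:4, rt; NaHCO3 work-up
Reagents that add atoms: water, O
Why: Acid-catalysed ketal hydrolysis of two unhindered dialkyl-ketone dioxolanes is fast at room temperature, while the aryl ester, methyl ester and benzyl ethers are stable to dilute aqueous acid.

Step 9
Reactants: 14 methyl 4-{[2,4-bis(benzyloxy)-6-(2-oxononyl)benzoyl]oxy}-2-hydroxy-6-(2-oxononyl)benzoate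
Product: 15 methyl 4-{[2,4-dihydroxy-6-(2-oxononyl)benzoyl]oxy}-2-hydroxy-6-(2-oxononyl)benzoate (CNP0110390.0)
Conditions: H2 (1 atm), 10% Pd/C, EtOAc, rt
Reagents that add atoms: none
Why: Neutral hydrogenolysis of the two aryl benzyl ethers ends the synthesis without acid or base; the non-conjugated dialkyl ketones and the depside ester are not reduced.

**Compound list**
1 | octanoyl chloride | CCCCCCCC(=O)Cl | starting material
2 | N-methoxy-N-methyloctanamide | CCCCCCCC(=O)N(C)OC | intermediate
3 | methyl 2,4-dihydroxy-6-methylbenzoate (methyl orsellinate) | COC(=O)c1c(C)cc(O)cc1O | starting material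
4 | methyl 2,4-bis(benzyloxy)-6-methylbenzoate | COC(=O)c1c(C)cc(OCc2ccccc2)cc1OCc1ccccc1 | intermediate
5 | methyl 2,4-bis(benzyloxy)-6-(lithiomethyl)benzoate (benzylic lithium dienolate, not isolated) | [Li]Cc1cc(OCc2ccccc2)cc(OCc2ccccc2)c1C(=O)OC | intermediate
6 | lithium hemiaminal alkoxide from 5 and 2 (tetrahedral adduct, not isolated) | CCCCCCCC(O[Li])(Cc1cc(OCc2ccccc2)cc(OCc2ccccc2)c1C(=O)OC)N(C)OC | intermediate
7 | methyl 2,4-bis(benzyloxy)-6-(2-oxononyl)benzoate | CCCCCCCC(=O)Cc1cc(OCc2ccccc2)cc(OCc2ccccc2)c1C(=O)OC | intermediate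
8 | methyl 2,4-bis(benzyloxy)-6-[(2-heptyl-1,3-dioxolan-2-yl)methyl]benzoate | CCCCCCCC1(Cc2cc(OCc3ccccc3)cc(OCc3ccccc3)c2C(=O)OC)OCCO1 | intermediate
9 | potassium 2,4-bis(benzyloxy)-6-[(2-heptyl-1,3-dioxolan-2-yl)methyl]benzoate (not isolated) | CCCCCCCC1(Cc2cc(OCc3ccccc3)cc(OCc3ccccc3)c2C(=O)[O-])OCCO1.[K+] | intermediate
10 | 2,4-bis(benzyloxy)-6-[(2-heptyl-1,3-dioxolan-2-yl)methyl]benzoic acid | CCCCCCCC1(Cc2cc(OCc3ccccc3)cc(OCc3ccccc3)c2C(=O)O)OCCO1 | intermediate
11 | methyl 6-[(2-heptyl-1,3-dioxolan-2-yl)methyl]-2,4-dihydroxybenzoate | CCCCCCCC1(Cc2cc(O)cc(O)c2C(=O)OC)OCCO1 | intermediate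
12 | O-acylisourea of 10 with DCC (not isolated) | CCCCCCCC1(Cc2cc(OCc3ccccc3)cc(OCc3ccccc3)c2C(=O)OC(=NC2CCCCC2)NC2CCCCC2)OCCO1 | intermediate
13 | methyl 4-({2,4-bis(benzyloxy)-6-[(2-heptyl-1,3-dioxolan-2-yl)methyl]benzoyl}oxy)-6-[(2-heptyl-1,3-dioxolan-2-yl)methyl]-2-hydroxybenzoate | CCCCCCCC1(Cc2cc(OC(=O)c3c(OCc4ccccc4)cc(OCc4ccccc4)cc3CC3(CCCCCCC)OCCO3)cc(O)c2C(=O)OC)OCCO1 | intermediate
14 | methyl 4-{[2,4-bis(benzyloxy)-6-(2-oxononyl)benzoyl]oxy}-2-hydroxy-6-(2-oxononyl)benzoate | CCCCCCCC(=O)Cc1cc(OC(=O)c2c(OCc3ccccc3)cc(OCc3ccccc3)cc2CC(=O)CCCCCCC)cc(O)c1C(=O)OC | intermediate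
15 | methyl 4-{[2,4-dihydroxy-6-(2-oxononyl)benzoyl]oxy}-2-hydroxy-6-(2-oxononyl)benzoate (achiral) | CCCCCCCC(=O)Cc1cc(OC(=O)c2c(O)cc(O)cc2CC(=O)CCCCCCC)cc(O)c1C(=O)OC | target

**Totals**
Total step count: 9. Longest linear sequence: 7 (steps 2, 3, 4, 5, 7, 8, 9); steps 1 and 6 are side branches.

**Three steps most likely to fail, with fallbacks**

Step 3 (Claisen-type acylation). The lithiated toluate can be quenched by the α-protons of the amide or attack a second ester molecule, giving low conversion. The fallback sets out from 4, which is lithiated to 5 as before and then treated with octanal (−78 → 0 °C). This vinylogous aldol addition is faster than acylation, and the adduct closes onto the ester in the flask to give racemic 6,8-bis(benzyloxy)-3-heptyl-3,4-dihydro-1H-isochromen-1-one F1. The lactone is opened with KOH in aqueous EtOH/THF to potassium 2,4-bis(benzyloxy)-6-(2-hydroxynonyl)benzoate F2, which after evaporation is O-methylated with MeI in DMF to methyl 2,4-bis(benzyloxy)-6-(2-hydroxynonyl)benzoate F3. F3 is oxidised at once with Dess–Martin periodinane (NaHCO3, CH2Cl2), which erases the racemic carbinol centre, and the fallback comes back to the route at 7.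

Step 7 (depside esterification). The acid is di-ortho-substituted, so the O-acylisourea may rearrange to an N-acylurea faster than the phenol attacks. The fallback sets out from 10, which is converted under neutral conditions with 1-chloro-N,N,2-trimethylprop-1-en-1-amine (CH2Cl2, 0 °C → rt, no HCl released) into the isolable 2,4-bis(benzyloxy)-6-[(2-heptyl-1,3-dioxolan-2-yl)methyl]benzoyl chloride F4. F4 is added to phenol 11 with Et3N and catalytic DMAP in CH2Cl2, where the more acidic 4-phenoxide is acylated, and the fallback comes back to the route at 13.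

Step 8 (double ketal hydrolysis on the depside). The freed ring-A ketone sits ortho to an activated aryl ester and could, via its enol, expel the phenol half as an isocoumarin under aqueous acid. The fallback sets out from 13 and reverses the order of the last two operations. Hydrogenolysis (H2, Pd/C, EtOAc) first gives methyl 4-({6-[(2-heptyl-1,3-dioxolan-2-yl)methyl]-2,4-dihydroxybenzoyl}oxy)-6-[(2-heptyl-1,3-dioxolan-2-yl)methyl]-2-hydroxybenzoate F5, in which the depside carbonyl is deactivated by the free ortho- and para-hydroxyls. The ketals are then removed by near-neutral exchange into dry acetone with catalytic PPTS at rt, and the fallback comes back to the route directly at 15.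

**Further compounds**
F1 | step 3 | 6,8-bis(benzyloxy)-3-heptyl-3,4-dihydro-1H-isochromen-1-one (racemic) | O=C1OC(CCCCCCC)Cc2cc(OCc3ccccc3)cc(OCc3ccccc3)c12
F2 | step 3 | potassium 2,4-bis(benzyloxy)-6-(2-hydroxynonyl)benzoate (racemic, not isolated) | CCCCCCCC(O)Cc1cc(OCc2ccccc2)cc(OCc2ccccc2)c1C(=O)[O-].[K+]
F3 | step 3 | methyl 2,4-bis(benzyloxy)-6-(2-hydroxynonyl)benzoate (racemic) | CCCCCCCC(O)Cc1cc(OCc2ccccc2)cc(OCc2ccccc2)c1C(=O)OC
F4 | step 7 | 2,4-bis(benzyloxy)-6-[(2-heptyl-1,3-dioxolan-2-yl)methyl]benzoyl chloride | CCCCCCCC1(Cc2cc(OCc3ccccc3)cc(OCc3ccccc3)c2C(=O)Cl)OCCO1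
F5 | step 8 | methyl 4-({6-[(2-heptyl-1,3-dioxolan-2-yl)methyl]-2,4-dihydroxybenzoyl}oxy)-6-[(2-heptyl-1,3-dioxolan-2-yl)methyl]-2-hydroxybenzoate | CCCCCCCC1(Cc2cc(OC(=O)c3c(O)cc(O)cc3CC3(CCCCCCC)OCCO3)cc(O)c2C(=O)OC)OCCO1
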